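**Retrosynthetic overview**

1. Target 21 ← methanolysis of the temporary δ-lactone (ring C, closed through O7) of tricyclic dihydrocoumarin 20.
2. 20 ← chromanone 18 + (E)-hex-2-enal 19 by carbene-catalysed oxidative [3+3] annulation, which forms the C8–C(benzylic) bond, the S side-chain centre and the ester oxidation level in one operation.
3. Enabling feature: in ring A of 18, C8 is the only unsubstituted carbon and sits ortho to the one free, acidic phenol (7-OH; the 5-OH is locked in a hydrogen bond to C4=O), so O7–C7=C8 reacts as the enol of a vinylogous acid and O7 then closes ring C.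
4. 18 ← Mitsunobu closure of ring B (O1–C2, inversion) in hydroxy ketone 16, whose two stereocentres come from an Evans syn-aldol unit; 16 ← aryllithium of 13 (future O1 as EE acetal, O5/O7 as MOM ethers) + Weinreb amide 6.
5. 13 ← 1,3-bis(methoxymethoxy)benzene by ortho-lithiation/prenylation, then C–H borylation/oxidation. Ring order: ring A purchased, ring B in step 8, temporary ring C in step 10, opened in step 11.

Key step: step 10

**Remarks on the chemistry**

- 1,3-Bis(methoxymethoxy)benzene 7 is taken as a catalogue compound (otherwise one step from resorcinol with MOMCl and i-Pr2NEt).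
- Assumption: the triazolium catalyst of step 10 follows the usual shielding model. Both antipodes of the precatalyst are commercial, so the antipode is used if a pilot run shows the opposite sense of induction.

**Route**

Step 1
Reactants: 1 (S)-4-benzyl-3-propanoyloxazolidin-2-one; 2 acetaldehyde
Product: 4 (S)-4-benzyl-3-[(2S,3R)-3-hydroxy-2-methylbutanoyl]oxazolidin-2-one, via Z-boron enolate 3 (not isolated)
Conditions: n-Bu2BOTf, i-Pr2NEt, CH2Cl2, 0 °C; then 2, −78 → 0 °C; then pH 7 buffer, MeOH, 30 % aq H2O2, 0 °C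
Reagents that add atoms: dibutylboron triflate, CCCCB(CCCC)OS(=O)(=O)C(F)(F)F (boron of intermediate 3 only)
Why: Evans syn-aldol reaction, in which the Z-boron enolate reacts through a closed chair transition state and the (S)-benzyl auxiliary shields one enolate face, should set C2 as S and C3 as R.

Step 2
Reactants: 4 (S)-4-benzyl-3-[(2S,3R)-3-hydroxy-2-methylbutanoyl]oxazolidin-2-one
Product: 5 (2S,3R)-3-hydroxy-N-methoxy-N,2-dimethylbutanamide
Conditions: MeNH(OMe)·HCl, AlMe3, CH2Cl2, −10 °C → rt; aq potassium sodium tartrate work-up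
Reagents that add atoms: N,O-dimethylhydroxylamine hydrochloride, CNOC.Cl
Why: Weinreb transamidation by the aluminium amide, assisted by the free β-hydroxyl, should release the auxiliary without touching either stereocentre.

Step 3
Reactants: 5 (2S,3R)-3-hydroxy-N-methoxy-N,2-dimethylbutanamide
Product: 6 (2S,3R)-N-methoxy-N,2-dimethyl-3-(triethylsilyloxy)butanamide
Conditions: TESCl, imidazole, CH2Cl2, 0 °C → rt
Reagents that add atoms: chlorotriethylsilane, CC[Si](Cl)(CC)CC
Why: Standard silylation of a secondary alcohol; the TES ether survives the aryllithium addition and is labile enough to leave together with the EE acetal in step 7.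

Step 4
Reactants: 7 1,3-bis(methoxymethoxy)benzene; 8 1-bromo-3-methylbut-2-ene (prenyl bromide)
Product: 10 1,3-bis(methoxymethoxy)-2-(3-methylbut-2-en-1-yl)benzene, via 2-lithio arene 9 (not isolated)
Conditions: n-BuLi, THF, 0 °C → rt; then CuI (10 mol %), 8, −78 °C → rt
Reagents that add atoms: n-butyllithium, [Li]CCCC (lithium of intermediate 9 only)
Why: Directed ortho-metalation at the carbon between the two OMOM groups, followed by copper-catalysed SN2 allylation of the aryllithium, should place the prenyl group unambiguously.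

Step 5
Reactants: 10 1,3-bis(methoxymethoxy)-2-(3-methylbut-2-en-1-yl)benzene
Product: 12 3,5-bis(methoxymethoxy)-4-(3-methylbut-2-en-1-yl)phenol, via aryl pinacol boronate 11 (not isolated)
Conditions: B2pin2, [Ir(OMe)(cod)]2 (1.5 mol %), 4,4'-di-tert-butyl-2,2'-bipyridine (3 mol %), THF, 60 °C; then 30 % aq H2O2, aq NaOH, THF, 0 °C
Reagents that add atoms: hydrogen peroxide, OO; bis(pinacolato)diboron, CC1(C)OB(OC1(C)C)B1OC(C)(C)C(C)(C)O1 (boron of intermediate 11 only)
Why: Sterically governed iridium-catalysed C–H borylation should take the only ring C–H without an ortho substituent (para to the prenyl group), and oxidation of the C–B bond gives the phenol whose oxygen becomes O1.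

Step 6
Reactants: 12 3,5-bis(methoxymethoxy)-4-(3-methylbut-2-en-1-yl)phenol
Product: 13 5-(1-ethoxyethoxy)-1,3-bis(methoxymethoxy)-2-(3-methylbut-2-en-1-yl)benzene (racemic at the acetal carbon)
Conditions: ethyl vinyl ether, PPTS (5 mol %), CH2Cl2, 0 °C → rt
Reagents that add atoms: ethyl vinyl ether, C=COCC
Why: Acid-catalysed addition of the phenol to the enol ether gives an EE acetal, which directs ortho-lithiation and can later be removed without loss of the two MOM ethers.

Step 7
Reactants: 13 5-(1-ethoxyethoxy)-1,3-bis(methoxymethoxy)-2-(3-methylbut-2-en-1-yl)benzene; 6 (2S,3R)-N-methoxy-N,2-dimethyl-3-(triethylsilyloxy)butanamide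
Product: 16 (2S,3R)-3-hydroxy-1-[6-hydroxy-2,4-bis(methoxymethoxy)-3-(3-methylbut-2-en-1-yl)phenyl]-2-methylbutan-1-one, via aryllithium 14 (not isolated), via protected ketone 15 (not isolated)
Conditions: n-BuLi, THF, 0 °C; then 6, −78 → 0 °C; H2O quench; then crude 15, PPTS (cat.), MeOH, rt
Reagents that add atoms: n-butyllithium, [Li]CCCC (lithium of intermediate 14 only)
Why: Directed ortho-metalation between OEE and OMOM (the two open ring positions are equivalent by symmetry) and Weinreb ketone synthesis give the aryl ketone without over-addition, and mild acidic methanolysis then removes only the EE acetal and the TES ether, so the single free phenol is the future O1.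

Step 8
Reactants: 16 (2S,3R)-3-hydroxy-1-[6-hydroxy-2,4-bis(methoxymethoxy)-3-(3-methylbut-2-en-1-yl)phenyl]-2-methylbutan-1-one
Product: 17 (2S,3S)-5,7-bis(methoxymethoxy)-2,3-dimethyl-6-(3-methylbut-2-en-1-yl)chroman-4-one
Conditions: PPh3, DIAD, THF, 0 °C → rt
Reagents that add atoms: none
Why: Intramolecular Mitsunobu etherification (6-exo-tet SN2 displacement of the oxyphosphonium by the only free phenol) should invert the carbinol carbon from R to S while C3 stays S, giving the trans-2,3-dimethylchromanone, which is also the thermodynamically preferred diastereomer.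

Step 9
Reactants: 17 (2S,3S)-5,7-bis(methoxymethoxy)-2,3-dimethyl-6-(3-methylbut-2-en-1-yl)chroman-4-one
Product: 18 (2S,3S)-5,7-dihydroxy-2,3-dimethyl-6-(3-methylbut-2-en-1-yl)chroman-4-one
Conditions: conc. HCl (cat.), MeOH, rt to 40 °C
Reagents that add atoms: none
Why: Acid-catalysed acetal exchange with methanol cleaves both MOM ethers; C2 is not enolisable and the trans arrangement at C3 is the thermodynamic one, so neither centre is at risk.

Step 10
Reactants: 18 (2S,3S)-5,7-dihydroxy-2,3-dimethyl-6-(3-methylbut-2-en-1-yl)chroman-4-one; 19 (E)-hex-2-enal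
Product: 20 (2S,3S,10S)-5-hydroxy-2,3-dimethyl-6-(3-methylbut-2-en-1-yl)-10-propyl-2,3,9,10-tetrahydro-4H,8H-pyrano[2,3-f]chromene-4,8-dione
Conditions: one enantiomer of 2-mesityl-5a,10b-dihydro-4H,6H-indeno[2,1-b][1,2,4]triazolo[4,3-d][1,4]oxazin-2-ium chloride (10 mol %), DBU (20 mol %), 3,3',5,5'-tetra-tert-butyl-4,4'-diphenoquinone (1.2 equiv), 4 Å molecular sieves, toluene/THF, rt
Reagents that add atoms: none
Why: The carbene adds to 19, the resulting enaminol is oxidised by the diphenoquinone to the α,β-unsaturated acyl azolium, and the 7-phenoxide of 18 attacks it as an enolate (O7–C7=C8), either by direct Michael addition through C8 or by 1,2-addition and a Claisen-type [3,3] shift, to form the C8–C10 bond; the transiently dearomatised cyclohexadienone then re-aromatises by tautomerisation and the 7-OH acylates onto the acyl azolium, releasing the carbene. The closest known reaction type is the oxidative carbene-catalysed [3+3] annulation of enals with 2-naphthols, electron-rich phenols and 1,3-dicarbonyl compounds to give 3,4-dihydrocoumarins and dihydropyranones. Ring C is closed first by the intermolecular conjugate C–C bond formation and then by a 6-exo-trig O-acylation (addition–elimination at the acyl azolium carbon). The new C10 stereocentre is set by the catalyst: the indane wall of the triazolium should block the Re face of the β-carbon so that C8 adds to the Si face and gives the S configuration, and the C2/C3 centres are too remote to override this. The step needs site selectivity, C- over O-acylation and face selectivity; C8 is the only free ring carbon because the prenyl group occupies C6, the 5-OH is tied up in its hydrogen bond to C4=O, and O-acylation of the 7-OH only gives an aryl enoate that the carbene returns to the acyl azolium, so only the C–C pathway is productive.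

Step 11
Reactants: 20 (2S,3S,10S)-5-hydroxy-2,3-dimethyl-6-(3-methylbut-2-en-1-yl)-10-propyl-2,3,9,10-tetrahydro-4H,8H-pyrano[2,3-f]chromene-4,8-dione
Product: 21 methyl (3S)-3-[(2S,3S)-5,7-dihydroxy-2,3-dimethyl-6-(3-methylbut-2-en-1-yl)-4-oxo-3,4-dihydro-2H-chromen-8-yl]hexanoate
Conditions: MeOH, Et3N, DMAP (10 mol %), 0 °C → rt; pH 6 phosphate buffer work-up
Reagents that add atoms: methanol, CO
Why: Base-catalysed transesterification of the aryl ester (a δ-lactone of an acidic phenol) by methanol should open the temporary ring to the methyl ester and the free 7-OH, and the benzylic centre is β to the ester and not enolisable.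

**Compound list**

1 | (S)-4-benzyl-3-propanoyloxazolidin-2-one | CCC(=O)N1[C@@H](Cc2ccccc2)COC1=O | starting material
2 | acetaldehyde | CC=O | starting material
3 | Z-dibutylboron enolate of 1 | C/C=C(\OB(CCCC)CCCC)N1[C@@H](Cc2ccccc2)COC1=O | intermediate
4 | (S)-4-benzyl-3-[(2S,3R)-3-hydroxy-2-methylbutanoyl]oxazolidin-2-one | C[C@@H](O)[C@H](C)C(=O)N1[C@@H](Cc2ccccc2)COC1=O | intermediate
5 | (2S,3R)-3-hydroxy-N-methoxy-N,2-dimethylbutanamide | C[C@@H](O)[C@H](C)C(=O)N(C)OC | intermediate
6 | (2S,3R)-N-methoxy-N,2-dimethyl-3-(triethylsilyloxy)butanamide | C[C@@H](O[Si](CC)(CC)CC)[C@H](C)C(=O)N(C)OC | intermediate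
7 | 1,3-bis(methoxymethoxy)benzene | COCOc1cccc(OCOC)c1 | starting material
8 | 1-bromo-3-methylbut-2-ene | CC(C)=CCBr | starting material
9 | [2,6-bis(methoxymethoxy)phenyl]lithium | COCOc1cccc(OCOC)c1[Li] | intermediate
10 | 1,3-bis(methoxymethoxy)-2-(3-methylbut-2-en-1-yl)benzene | COCOc1cccc(OCOC)c1CC=C(C)C | intermediate
11 | 2-[3,5-bis(methoxymethoxy)-4-(3-methylbut-2-en-1-yl)phenyl]-4,4,5,5-tetramethyl-1,3,2-dioxaborolane | COCOc1cc(B2OC(C)(C)C(C)(C)O2)cc(OCOC)c1CC=C(C)C | intermediate
12 | 3,5-bis(methoxymethoxy)-4-(3-methylbut-2-en-1-yl)phenol | COCOc1cc(O)cc(OCOC)c1CC=C(C)C | intermediate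
13 | 5-(1-ethoxyethoxy)-1,3-bis(methoxymethoxy)-2-(3-methylbut-2-en-1-yl)benzene (racemic acetal carbon) | CCOC(C)Oc1cc(OCOC)c(CC=C(C)C)c(OCOC)c1 | intermediate
14 | [6-(1-ethoxyethoxy)-2,4-bis(methoxymethoxy)-3-(3-methylbut-2-en-1-yl)phenyl]lithium | CCOC(C)Oc1cc(OCOC)c(CC=C(C)C)c(OCOC)c1[Li] | intermediate
15 | (2S,3R)-1-[6-(1-ethoxyethoxy)-2,4-bis(methoxymethoxy)-3-(3-methylbut-2-en-1-yl)phenyl]-2-methyl-3-(triethylsilyloxy)butan-1-one (both acetal epimers) | C[C@@H](O[Si](CC)(CC)CC)[C@H](C)C(=O)c1c(OC(C)OCC)cc(OCOC)c(CC=C(C)C)c1OCOC | intermediate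
16 | (2S,3R)-3-hydroxy-1-[6-hydroxy-2,4-bis(methoxymethoxy)-3-(3-methylbut-2-en-1-yl)phenyl]-2-methylbutan-1-one | C[C@@H](O)[C@H](C)C(=O)c1c(O)cc(OCOC)c(CC=C(C)C)c1OCOC | intermediate
17 | (2S,3S)-5,7-bis(methoxymethoxy)-2,3-dimethyl-6-(3-methylbut-2-en-1-yl)chroman-4-one | C[C@@H]1Oc2cc(OCOC)c(CC=C(C)C)c(OCOC)c2C(=O)[C@H]1C | intermediate
18 | (2S,3S)-5,7-dihydroxy-2,3-dimethyl-6-(3-methylbut-2-en-1-yl)chroman-4-one | C[C@@H]1Oc2cc(O)c(CC=C(C)C)c(O)c2C(=O)[C@H]1C | intermediate
19 | (E)-hex-2-enal | CCC/C=C/C=O | starting material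
20 | (2S,3S,10S)-5-hydroxy-2,3-dimethyl-6-(3-methylbut-2-en-1-yl)-10-propyl-2,3,9,10-tetrahydro-4H,8H-pyrano[2,3-f]chromene-4,8-dione | CCC[C@H]1CC(=O)Oc2c(CC=C(C)C)c(O)c3c(c21)O[C@@H](C)[C@H](C)C3=O | intermediate
21 | methyl (3S)-3-[(2S,3S)-5,7-dihydroxy-2,3-dimethyl-6-(3-methylbut-2-en-1-yl)-4-oxo-3,4-dihydro-2H-chromen-8-yl]hexanoate | CCC[C@@H](CC(=O)OC)c1c(O)c(CC=C(C)C)c(O)c2c1O[C@@H](C)[C@H](C)C2=O | target

**Step count and risks**

Total step count: 11 steps. Longest linear sequence: 8 steps (7 → 21 through steps 4–11; equally 1 → 21 through steps 1–3 and 7–11).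

Steps most likely to fail:

1. Step 10. The acylphloroglucinol enol may add too slowly to the acyl azolium, the electron-rich phenol may be oxidised by the quinone, or the facial selectivity may be poor. The fallback sets out from 18 and comes back at 20. 18 is condensed with butanal and 2,2-dimethyl-1,3-dioxane-4,6-dione (pyridine cat., MeCN, 60–80 °C). Knoevenagel condensation gives the alkylidene malonate, C8 adds in a Friedel–Crafts/Michael sense, and the 7-OH closes the lactone with loss of acetone and carbon dioxide. Without a chiral catalyst this should give 20 together with its C10 epimer, (2S,3S,10R)-5-hydroxy-2,3-dimethyl-6-(3-methylbut-2-en-1-yl)-10-propyl-2,3,9,10-tetrahydro-4H,8H-pyrano[2,3-f]chromene-4,8-dione F1. Because C2 and C3 are fixed, the two are diastereomers and are separated by chromatography or crystallisation.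

2. Step 7. Lateral lithiation of the doubly activated prenyl CH2 may compete, the hindered aryllithium may add slowly to the α-branched amide, or the amide may epimerise at its α-carbon. The fallback sets out from 12 (side-chain unit taken from 4) and comes back at 17; it forms O1–C2 first and C4–C4a last, with no aryllithium. 4 is methanolysed with MeOMgBr in MeOH to methyl (2S,3R)-3-hydroxy-2-methylbutanoate F2. Intermolecular Mitsunobu etherification of 12 with this ester (PPh3, DIAD, toluene) inverts the carbinol carbon and gives methyl (2S,3S)-3-[3,5-bis(methoxymethoxy)-4-(3-methylbut-2-en-1-yl)phenoxy]-2-methylbutanoate F3. Saponification with LiOH in THF/H2O gives (2S,3S)-3-[3,5-bis(methoxymethoxy)-4-(3-methylbut-2-en-1-yl)phenoxy]-2-methylbutanoic acid F4. Intramolecular Friedel–Crafts acylation through the mixed trifluoroacetic anhydride (TFAA, 2,6-di-tert-butylpyridine, CH2Cl2, 0 °C) onto either of the two equivalent ortho carbons closes ring B to 17.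

3. Step 8. The activated β-hydroxy ketone may dehydrate by an E1cB pathway to the tigloyl ketone, whose unselective re-closure would erode the configuration at C2; C3 may also epimerise. The fallback sets out from 13 and comes back at 17; it accepts the enone and sets C2 by catalysis. Aryllithium 14 (from 13 as in step 7) is acylated with (E)-N-methoxy-N,2-dimethylbut-2-enamide to give (E)-1-[6-(1-ethoxyethoxy)-2,4-bis(methoxymethoxy)-3-(3-methylbut-2-en-1-yl)phenyl]-2-methylbut-2-en-1-one F5. PPTS in MeOH removes the acetal to give (E)-1-[6-hydroxy-2,4-bis(methoxymethoxy)-3-(3-methylbut-2-en-1-yl)phenyl]-2-methylbut-2-en-1-one F6. Cinchona-alkaloid-catalysed asymmetric intramolecular oxa-Michael addition (quinidine or quinine, whichever pseudo-enantiomer gives the 2S series; chlorobenzene, rt) should give 17 together with its cis epimer, (2S,3R)-5,7-bis(methoxymethoxy)-2,3-dimethyl-6-(3-methylbut-2-en-1-yl)chroman-4-one F7. The cis epimer is equilibrated at C3 to the trans compound 17 with Et3N.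

**Further compounds**

F1 | step 10 | (2S,3S,10R)-5-hydroxy-2,3-dimethyl-6-(3-methylbut-2-en-1-yl)-10-propyl-2,3,9,10-tetrahydro-4H,8H-pyrano[2,3-f]chromene-4,8-dione | CCC[C@@H]1CC(=O)Oc2c(CC=C(C)C)c(O)c3c(c21)O[C@@H](C)[C@H](C)C3=O
F2 | step 7 | methyl (2S,3R)-3-hydroxy-2-methylbutanoate | C[C@@H](O)[C@H](C)C(=O)OC
F3 | step 7 | methyl (2S,3S)-3-[3,5-bis(methoxymethoxy)-4-(3-methylbut-2-en-1-yl)phenoxy]-2-methylbutanoate | C[C@H](Oc1cc(OCOC)c(CC=C(C)C)c(OCOC)c1)[C@H](C)C(=O)OC
F4 | step 7 | (2S,3S)-3-[3,5-bis(methoxymethoxy)-4-(3-methylbut-2-en-1-yl)phenoxy]-2-methylbutanoic acid | C[C@H](Oc1cc(OCOC)c(CC=C(C)C)c(OCOC)c1)[C@H](C)C(=O)O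
F5 | step 8 | (E)-1-[6-(1-ethoxyethoxy)-2,4-bis(methoxymethoxy)-3-(3-methylbut-2-en-1-yl)phenyl]-2-methylbut-2-en-1-one | C/C=C(\C)C(=O)c1c(OC(C)OCC)cc(OCOC)c(CC=C(C)C)c1OCOC
F6 | step 8 | (E)-1-[6-hydroxy-2,4-bis(methoxymethoxy)-3-(3-methylbut-2-en-1-yl)phenyl]-2-methylbut-2-en-1-one | C/C=C(\C)C(=O)c1c(O)cc(OCOC)c(CC=C(C)C)c1OCOC
F7 | step 8 | (2S,3R)-5,7-bis(methoxymethoxy)-2,3-dimethyl-6-(3-methylbut-2-en-1-yl)chroman-4-one | C[C@@H]1Oc2cc(OCOC)c(CC=C(C)C)c(OCOC)c2C(=O)[C@@H]1C
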